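**Retrosynthetic overview**

1. Rings: acacetin unit A (benzo), C (pyranone), B (4-methoxyphenyl), unprimed locants; 6-linked unit D (benzo), E (pyranone), F (4-hydroxyphenyl), double-primed locants. The strategy rests on ring A: a phloroglucinol whose C5–O, C7–O and C8a–O have three different fates and whose C8, between C7–O and C8a–O, carries the hindered bond to C6'' of ring D.
2. Target 29 ⇐ protected biflavone 27 (desilylation; BCl3 cleavage of the benzyl ether and of the peri C5 ethyl and C5'' methyl ethers).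
3. Ring E ⇐ Baker–Venkataraman aroylation and cyclodehydration on ring D after debenzylation and ortho-acetylation; ring C ⇐ 6-endo cyclisation of an o-hydroxyaryl ynone grown on ring A by phenol-directed formylation and acetylide addition.
4. Ring A ⇐ Danheiser benzannulation of aryl siloxyalkyne 6 with 3-ethoxycyclobutenone 10 (forms C8–C8a, C6–C7, C4a–C8a); the C8–C6'' bond is the aryl–alkyne bond of 6, which is made from aldehyde 1 in three steps.
5. Order of ring formation: D (purchased) → A → C → E; rings B and F enter as 4-ethynylanisole and 4-(benzyloxy)benzoyl chloride.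

Key step: step 5

Assumption: the target SMILES carries no descriptor for the C8–C6'' biaryl axis, so the racemic mixture of atropisomers is taken as the goal and the axis is not controlled.

**Route**

Step 1
Reactants: 1 4-hydroxy-2,6-dimethoxybenzaldehyde
Product: 2 4-(benzyloxy)-2,6-dimethoxybenzaldehyde
Conditions: BnBr, K2CO3, DMF, rt
Reagents that add atoms: benzyl bromide BrCc1ccccc1
Why: Williamson etherification of the acidic, aldehyde-conjugated phenoxide, the only nucleophilic site, should give the benzyl ether that later releases the oxygen destined to become O1''.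

Step 2
Reactants: 2 4-(benzyloxy)-2,6-dimethoxybenzaldehyde
Product: 3 5-(benzyloxy)-2-ethynyl-1,3-dimethoxybenzene
Conditions: dimethyl (1-diazo-2-oxopropyl)phosphonate, K2CO3, MeOH/THF, rt
Reagents that add atoms: dimethyl (1-diazo-2-oxopropyl)phosphonate COP(=O)(OC)C(=[N+]=[N-])C(C)=O
Why: Seyferth–Gilbert homologation in the Ohira–Bestmann form converts the aryl aldehyde into the terminal alkyne through a diazoalkene and carbene 1,2-shift under mild methoxide conditions that leave the ethers untouched.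

Step 3
Reactants: 3 5-(benzyloxy)-2-ethynyl-1,3-dimethoxybenzene
Product: 6 ({[4-(benzyloxy)-2,6-dimethoxyphenyl]ethynyl}oxy)triisopropylsilane, via lithium acetylide 4 (not isolated), via lithium ynolate 5 (not isolated)
Conditions: n-BuLi, THF, −78 °C; t-BuOOLi (from t-BuOOH and LiN(SiMe3)2), −78 → 0 °C; TIPSOTf, −78 → 0 °C
Reagents that add atoms: tert-butyl hydroperoxide CC(C)(C)OO; triisopropylsilyl trifluoromethanesulfonate CC(C)[Si](OS(=O)(=O)C(F)(F)F)(C(C)C)C(C)C
Why: Oxidation of a lithium acetylide by lithium tert-butyl peroxide to the lithium ynolate, followed by O-silylation with a bulky silyl triflate, is the established way from terminal alkynes to isolable triisopropylsiloxyalkynes.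

Step 4
Reactants: 7 ethoxyacetylene; 8 acetyl chloride
Product: 10 3-ethoxycyclobut-2-en-1-one, via ketene 9 (not isolated)
Conditions: Et3N, MeCN, 0 °C → rt
Reagents that add atoms: none
Why: Dehydrochlorination of acetyl chloride gives ketene, which undergoes the known [2+2] cycloaddition with the ynol ether, the nucleophilic CH terminus attacking the ketene carbonyl carbon.

Step 5
Reactants: 6 ({[4-(benzyloxy)-2,6-dimethoxyphenyl]ethynyl}oxy)triisopropylsilane; 10 3-ethoxycyclobut-2-en-1-one
Product: 15 4'-(benzyloxy)-4-ethoxy-2',6'-dimethoxy-6-[(triisopropylsilyl)oxy]biphenyl-2-ol, via ethoxyvinylketene 11 (not isolated), via vinylcyclobutenone 12 (not isolated), via dienylketene 13 (not isolated), via cyclohexadienone 14 (not isolated)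
Conditions: toluene, 80 → 110 °C, sealed tube
Reagents that add atoms: none
Why: Heating opens cyclobutenone 10 by four-electron electrocyclic cleavage to 3-ethoxyvinylketene 11, whose ketene C=C adds [2+2] to the electron-rich siloxyalkyne 6 to give 4-vinylcyclobutenone 12; a second four-electron opening gives dienylketene 13, and six-electron electrocyclisation followed by tautomerisation of dienone 14 should deliver the phenol. This is the Danheiser benzannulation of cyclobutenones with siloxyalkynes, a known route to resorcinol monosilyl ethers. Ring A is the only ring closed, by six-electron electrocyclic closure between the ketene carbon (future C8a) and the terminal methylene (future C4a), after C8–C8a and C6–C7 have been made in the [2+2] event. No stereocentre is created, and the stereocentre of 12 vanishes on ring opening. The step needs a regioselective ketene–alkyne union, and the oxygen lone pair of the ynol ether secures it by making the aryl-bearing alkyne carbon the nucleophile that attacks the ketene carbonyl carbon, so that the aryl group ends between the new phenol and the siloxy carbon and para to the ethoxy group. Since only oxygens flanking the aryl-bearing carbon can then become O1, the later pyranone closure can give only the C8-linked flavone, and the tetra-ortho-substituted biaryl bond is carried in as the aryl–alkyne bond and never has to be made by coupling.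

Step 6
Reactants: 15 4'-(benzyloxy)-4-ethoxy-2',6'-dimethoxy-6-[(triisopropylsilyl)oxy]biphenyl-2-ol
Product: 16 4'-(benzyloxy)-4-ethoxy-2-hydroxy-2',6'-dimethoxy-6-[(triisopropylsilyl)oxy]biphenyl-3-carbaldehyde
Conditions: MgCl2, Et3N, (CH2O)n, MeCN, reflux
Reagents that add atoms: paraformaldehyde (as formaldehyde) C=O
Why: The magnesium-mediated ortho-formylation (Casnati–Skattebøl reaction) acts only through the magnesium phenoxide, so the single free ortho position of ring A (future C4a) should be formylated while the equally electron-rich trialkoxy ring D, which a Friedel–Crafts acetylation would also attack, is left alone.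

Step 7
Reactants: 16 4'-(benzyloxy)-4-ethoxy-2-hydroxy-2',6'-dimethoxy-6-[(triisopropylsilyl)oxy]biphenyl-3-carbaldehyde; 17 1-ethynyl-4-methoxybenzene
Product: 19 4'-(benzyloxy)-4-ethoxy-3-[1-hydroxy-3-(4-methoxyphenyl)prop-2-yn-1-yl]-2',6'-dimethoxy-6-[(triisopropylsilyl)oxy]biphenyl-2-ol (racemic), via alkynylmagnesium bromide 18 (not isolated)
Conditions: 17, EtMgBr, THF, 0 °C → rt; then 16 (3 equiv of 18 used), 0 → 40 °C; aq. NH4Cl
Reagents that add atoms: none
Why: 1,2-Addition of an alkynyl Grignard reagent to a salicylaldehyde held as its magnesium phenoxide chelate (the first equivalent deprotonates the phenol) should give the propargylic alcohol, whose new carbinol centre forms racemic and is destroyed in step 8.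

Step 8
Reactants: 19 the propargylic alcohol
Product: 20 1-{4'-(benzyloxy)-4-ethoxy-2-hydroxy-2',6'-dimethoxy-6-[(triisopropylsilyl)oxy]biphenyl-3-yl}-3-(4-methoxyphenyl)prop-2-yn-1-one
Conditions: MnO2, CH2Cl2, rt (crude 19 used at once)
Reagents that add atoms: none
Why: MnO2 oxidises the doubly activated benzylic and propargylic alcohol selectively and should leave the hindered phenol, the silyl ether and the benzyl ether alone.

Step 9
Reactants: 20 the o-hydroxyaryl ynone
Product: 21 8-[4-(benzyloxy)-2,6-dimethoxyphenyl]-5-ethoxy-2-(4-methoxyphenyl)-7-[(triisopropylsilyl)oxy]-4H-chromen-4-one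
Conditions: DMAP (20 mol %), DMF, 40 °C
Reagents that add atoms: none
Why: DMAP-catalysed cyclisation of an o-alkynoylphenol (conjugate addition of DMAP to the ynone, then intramolecular addition–elimination by the phenoxide) should close pyranone ring C in the 6-endo sense and avoid the 5-exo aurone.

Step 10
Reactants: 21 the benzyl-protected flavone
Product: 22 5-ethoxy-8-(4-hydroxy-2,6-dimethoxyphenyl)-2-(4-methoxyphenyl)-7-[(triisopropylsilyl)oxy]-4H-chromen-4-one
Conditions: H2 (1 atm), Pd/C, EtOAc/MeOH, rt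
Reagents that add atoms: none
Why: Hydrogenolysis of the single aryl benzyl ether over palladium on carbon should free the ring D phenol, since the aryl silyl ether, the alkyl ethers and the conjugated pyranone are not reduced at one atmosphere.

Step 11
Reactants: 22 the ring D phenol
Product: 23 8-(3-acetyl-4-hydroxy-2,6-dimethoxyphenyl)-5-ethoxy-2-(4-methoxyphenyl)-7-[(triisopropylsilyl)oxy]-4H-chromen-4-one (racemic about the biaryl axis)
Conditions: Ac2O, BF3·OEt2, ClCH2CH2Cl, 0 → 50 °C; then aq. NaOAc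
Reagents that add atoms: acetic anhydride CC(=O)OC(C)=O
Why: BF3-mediated Friedel–Crafts acetylation (O-acetylation then Fries shift) of a 3,5-dimethoxyphenol should go ortho to the hydroxyl, the two ortho sites of ring D being equivalent and the para site blocked, while the BF3-complexed flavone rings are deactivated; the biaryl axis becomes stereogenic here and forms racemic.

Step 12
Reactants: 23 the ring D acetophenone; 24 4-(benzyloxy)benzoyl chloride
Product: 26 1-[4-(benzyloxy)phenyl]-3-{3-[5-ethoxy-2-(4-methoxyphenyl)-4-oxo-7-[(triisopropylsilyl)oxy]-4H-chromen-8-yl]-6-hydroxy-2,4-dimethoxyphenyl}propane-1,3-dione, via dilithium enolate phenoxide 25 (not isolated)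
Conditions: LiN(SiMe3)2 (4 equiv), THF, −78 → −20 °C; then 24, −78 °C → rt; aq. NH4Cl
Reagents that add atoms: none
Why: In the one-flask lithium amide variant of the Baker–Venkataraman synthesis the enolate phenoxide dianion is acylated on carbon by the aroyl chloride to the 1,3-diketone, and the hindered amide base should not attack the existing flavone.

Step 13
Reactants: 26 the 1,3-diketone
Product: 27 8-{2-[4-(benzyloxy)phenyl]-5,7-dimethoxy-4-oxo-4H-chromen-6-yl}-5-ethoxy-2-(4-methoxyphenyl)-7-[(triisopropylsilyl)oxy]-4H-chromen-4-one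
Conditions: p-TsOH·H2O (cat.), toluene, 90 °C
Reagents that add atoms: none
Why: Acid-catalysed cyclodehydration of the o-hydroxyaryl 1,3-diketone (6-exo-trig hemiketal formation, then loss of water) should close pyranone ring E under anhydrous conditions that spare the silyl and benzyl ethers.

Step 14
Reactants: 27 the protected biflavone
Product: 28 8-{2-[4-(benzyloxy)phenyl]-5,7-dimethoxy-4-oxo-4H-chromen-6-yl}-5-ethoxy-7-hydroxy-2-(4-methoxyphenyl)-4H-chromen-4-one
Conditions: Bu4NF, AcOH, THF, 0 °C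
Reagents that add atoms: none
Why: Fluoride cleaves the aryl silyl ether at silicon, and the acetic acid buffer keeps the phenoxide from opening the base-sensitive pyranones.

Step 15
Reactants: 28 the C7 phenol
Product: 29 5,7-dihydroxy-8-[5-hydroxy-2-(4-hydroxyphenyl)-7-methoxy-4-oxo-4H-chromen-6-yl]-2-(4-methoxyphenyl)-4H-chromen-4-one (target)
Conditions: BCl3, CH2Cl2, −78 °C → rt; then H2O
Reagents that add atoms: none
Why: BCl3 should cleave the benzyl ether and, through six-membered chelates with the C4 and C4'' carbonyls, the peri C5 ethyl and C5'' methyl ethers, while the non-chelated C7'' and C4' methyl ethers are inert to BCl3 at or below room temperature.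

**Compound list**

1 | 4-hydroxy-2,6-dimethoxybenzaldehyde | COc1cc(O)cc(OC)c1C=O | starting material
2 | 4-(benzyloxy)-2,6-dimethoxybenzaldehyde | COc1cc(OCc2ccccc2)cc(OC)c1C=O | intermediate
3 | 5-(benzyloxy)-2-ethynyl-1,3-dimethoxybenzene | C#Cc1c(OC)cc(OCc2ccccc2)cc1OC | intermediate
4 | lithium [4-(benzyloxy)-2,6-dimethoxyphenyl]acetylide | [Li]C#Cc1c(OC)cc(OCc2ccccc2)cc1OC | intermediate
5 | lithium [4-(benzyloxy)-2,6-dimethoxyphenyl]ethynolate | [Li]OC#Cc1c(OC)cc(OCc2ccccc2)cc1OC | intermediate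
6 | ({[4-(benzyloxy)-2,6-dimethoxyphenyl]ethynyl}oxy)triisopropylsilane | CC(C)[Si](OC#Cc1c(OC)cc(OCc2ccccc2)cc1OC)(C(C)C)C(C)C | intermediate
7 | ethoxyacetylene | C#COCC | starting material
8 | acetyl chloride | CC(=O)Cl | starting material
9 | ketene | C=C=O | intermediate
10 | 3-ethoxycyclobut-2-en-1-one | CCOC1=CC(=O)C1 | intermediate
11 | 3-ethoxybuta-1,3-dien-1-one (ethoxyvinylketene) | C=C(OCC)C=C=O | intermediate
12 | 2-[4-(benzyloxy)-2,6-dimethoxyphenyl]-4-(1-ethoxyvinyl)-3-[(triisopropylsilyl)oxy]cyclobut-2-en-1-one (racemic) | O=C1C(c2c(OC)cc(OCc3ccccc3)cc2OC)=C(O[Si](C(C)C)(C(C)C)C(C)C)C1C(OCC)=C | intermediate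
13 | (3E)-2-[4-(benzyloxy)-2,6-dimethoxyphenyl]-5-ethoxy-3-[(triisopropylsilyl)oxy]hexa-1,3,5-trien-1-one (ketene carbon and ethoxyvinyl group cis) | O=C=C(c1c(OC)cc(OCc2ccccc2)cc1OC)/C(O[Si](C(C)C)(C(C)C)C(C)C)=C\C(OCC)=C | intermediate
14 | 2-[4-(benzyloxy)-2,6-dimethoxyphenyl]-5-ethoxy-3-[(triisopropylsilyl)oxy]cyclohexa-2,4-dien-1-one | O=C1CC(OCC)=CC(O[Si](C(C)C)(C(C)C)C(C)C)=C1c1c(OC)cc(OCc2ccccc2)cc1OC | intermediate
15 | 4'-(benzyloxy)-4-ethoxy-2',6'-dimethoxy-6-[(triisopropylsilyl)oxy]biphenyl-2-ol | CCOc1cc(O)c(-c2c(OC)cc(OCc3ccccc3)cc2OC)c(O[Si](C(C)C)(C(C)C)C(C)C)c1 | intermediate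
16 | 4'-(benzyloxy)-4-ethoxy-2-hydroxy-2',6'-dimethoxy-6-[(triisopropylsilyl)oxy]biphenyl-3-carbaldehyde | O=Cc1c(OCC)cc(O[Si](C(C)C)(C(C)C)C(C)C)c(-c2c(OC)cc(OCc3ccccc3)cc2OC)c1O | intermediate
17 | 1-ethynyl-4-methoxybenzene (4-ethynylanisole) | C#Cc1ccc(OC)cc1 | starting material
18 | [(4-methoxyphenyl)ethynyl]magnesium bromide | COc1ccc(cc1)C#C[Mg]Br | intermediate
19 | 4'-(benzyloxy)-4-ethoxy-3-[1-hydroxy-3-(4-methoxyphenyl)prop-2-yn-1-yl]-2',6'-dimethoxy-6-[(triisopropylsilyl)oxy]biphenyl-2-ol (racemic) | COc1ccc(cc1)C#CC(O)c1c(OCC)cc(O[Si](C(C)C)(C(C)C)C(C)C)c(-c2c(OC)cc(OCc3ccccc3)cc2OC)c1O | intermediate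
20 | 1-{4'-(benzyloxy)-4-ethoxy-2-hydroxy-2',6'-dimethoxy-6-[(triisopropylsilyl)oxy]biphenyl-3-yl}-3-(4-methoxyphenyl)prop-2-yn-1-one | COc1ccc(cc1)C#CC(=O)c1c(OCC)cc(O[Si](C(C)C)(C(C)C)C(C)C)c(-c2c(OC)cc(OCc3ccccc3)cc2OC)c1O | intermediate
21 | 8-[4-(benzyloxy)-2,6-dimethoxyphenyl]-5-ethoxy-2-(4-methoxyphenyl)-7-[(triisopropylsilyl)oxy]-4H-chromen-4-one | CCOc1cc(O[Si](C(C)C)(C(C)C)C(C)C)c(-c2c(OC)cc(OCc3ccccc3)cc2OC)c2oc(-c3ccc(OC)cc3)cc(=O)c12 | intermediate
22 | 5-ethoxy-8-(4-hydroxy-2,6-dimethoxyphenyl)-2-(4-methoxyphenyl)-7-[(triisopropylsilyl)oxy]-4H-chromen-4-one | CCOc1cc(O[Si](C(C)C)(C(C)C)C(C)C)c(-c2c(OC)cc(O)cc2OC)c2oc(-c3ccc(OC)cc3)cc(=O)c12 | intermediate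
23 | 8-(3-acetyl-4-hydroxy-2,6-dimethoxyphenyl)-5-ethoxy-2-(4-methoxyphenyl)-7-[(triisopropylsilyl)oxy]-4H-chromen-4-one (racemic about the biaryl axis) | CCOc1cc(O[Si](C(C)C)(C(C)C)C(C)C)c(-c2c(OC)c(C(C)=O)c(O)cc2OC)c2oc(-c3ccc(OC)cc3)cc(=O)c12 | intermediate
24 | 4-(benzyloxy)benzoyl chloride | O=C(Cl)c1ccc(OCc2ccccc2)cc1 | starting material
25 | dilithium enolate phenoxide of 23 | CCOc1cc(O[Si](C(C)C)(C(C)C)C(C)C)c(-c2c(OC)c(C(=C)O[Li])c(O[Li])cc2OC)c2oc(-c3ccc(OC)cc3)cc(=O)c12 | intermediate
26 | 1-[4-(benzyloxy)phenyl]-3-{3-[5-ethoxy-2-(4-methoxyphenyl)-4-oxo-7-[(triisopropylsilyl)oxy]-4H-chromen-8-yl]-6-hydroxy-2,4-dimethoxyphenyl}propane-1,3-dione (racemic about the biaryl axis) | CCOc1cc(O[Si](C(C)C)(C(C)C)C(C)C)c(-c2c(OC)c(C(=O)CC(=O)c3ccc(OCc4ccccc4)cc3)c(O)cc2OC)c2oc(-c3ccc(OC)cc3)cc(=O)c12 | intermediate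
27 | 8-{2-[4-(benzyloxy)phenyl]-5,7-dimethoxy-4-oxo-4H-chromen-6-yl}-5-ethoxy-2-(4-methoxyphenyl)-7-[(triisopropylsilyl)oxy]-4H-chromen-4-one (racemic about the biaryl axis) | CCOc1cc(O[Si](C(C)C)(C(C)C)C(C)C)c(-c2c(OC)cc3oc(-c4ccc(OCc5ccccc5)cc4)cc(=O)c3c2OC)c2oc(-c3ccc(OC)cc3)cc(=O)c12 | intermediate
28 | 8-{2-[4-(benzyloxy)phenyl]-5,7-dimethoxy-4-oxo-4H-chromen-6-yl}-5-ethoxy-7-hydroxy-2-(4-methoxyphenyl)-4H-chromen-4-one (racemic about the biaryl axis) | CCOc1cc(O)c(-c2c(OC)cc3oc(-c4ccc(OCc5ccccc5)cc4)cc(=O)c3c2OC)c2oc(-c3ccc(OC)cc3)cc(=O)c12 | intermediate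
29 | 5,7-dihydroxy-8-[5-hydroxy-2-(4-hydroxyphenyl)-7-methoxy-4-oxo-4H-chromen-6-yl]-2-(4-methoxyphenyl)-4H-chromen-4-one (racemic about the biaryl axis) | COc1ccc(-c2cc(=O)c3c(O)cc(O)c(-c4c(OC)cc5oc(-c6ccc(O)cc6)cc(=O)c5c4O)c3o2)cc1 | target

**Step count and risks**

Total steps: 15. Longest linear sequence: 14 steps (steps 1–3 and 5–15; step 4 is a one-step side branch).

Steps most likely to fail:

1. Step 5 (benzannulation). The transient ethoxyvinylketene may dimerise, or acylate the product phenol, faster than it adds to the doubly ortho-substituted aryl alkyne, and prolonged heating may isomerise the siloxyalkyne to a silylketene before it is trapped. The fallback gives up building ring A and makes the biaryl bond by cross-coupling. It sets out from aldehyde 2 and returns at phenol 15. Pinnick oxidation of 2 (NaClO2, NaH2PO4, 2-methylbut-2-ene, t-BuOH/H2O) should give 4-(benzyloxy)-2,6-dimethoxybenzoic acid F1, and decarboxylative ipso-bromination (Bu4NBr3, K3PO4, MeCN, 100 °C) should give 5-(benzyloxy)-2-bromo-1,3-dimethoxybenzene F2. Commercial 5-ethoxybenzene-1,3-diol is converted with MOMCl and i-Pr2NEt into 1-ethoxy-3,5-bis(methoxymethoxy)benzene F3, which is lithiated between the two acetal oxygens (n-BuLi, THF, 0 °C) and quenched with B(OMe)3 to give [4-ethoxy-2,6-bis(methoxymethoxy)phenyl]boronic acid F4. Suzuki–Miyaura coupling of F2 with F4 (Pd(OAc)2, SPhos, K3PO4, toluene/H2O, 100 °C) should give 4'-(benzyloxy)-4-ethoxy-2',6'-dimethoxy-2,6-bis(methoxymethoxy)biphenyl F5. HCl in MeOH removes both acetals to give the symmetric 4'-(benzyloxy)-4-ethoxy-2',6'-dimethoxybiphenyl-2,6-diol F6. Monosilylation with TIPSOTf (1 equiv) and 2,6-lutidine then gives 15; the two hydroxyls are equivalent, so only bis-silylation competes and it can be recycled.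

2. Step 11 (acetylation of ring D). The Lewis acid may strip the triisopropylsilyl ether, or the reaction may stall at the O-acetate without migration to carbon. The fallback builds the acetyl group in two one-carbon stages under non-acidic conditions. It sets out from phenol 22 and returns at acetophenone 23. Magnesium-mediated ortho-formylation (MgCl2, Et3N, (CH2O)n, MeCN, reflux) should give 3-[5-ethoxy-2-(4-methoxyphenyl)-4-oxo-7-[(triisopropylsilyl)oxy]-4H-chromen-8-yl]-6-hydroxy-2,4-dimethoxybenzaldehyde F7. MeTi(Oi-Pr)3 (THF, −20 °C → rt), which methylates aldehydes but not the vinylogous ester carbonyl of the flavone, should give 5-ethoxy-8-[4-hydroxy-3-(1-hydroxyethyl)-2,6-dimethoxyphenyl]-2-(4-methoxyphenyl)-7-[(triisopropylsilyl)oxy]-4H-chromen-4-one F8. Oxidation with MnO2 in CH2Cl2 then gives 23.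

3. Step 15 (global deprotection). Cleavage of the peri ethyl ether may stay incomplete, and forcing it may take off the non-chelated C7'' or C4' methyl ether as well. The fallback separates the cleavages by mechanism. It sets out from 28 and returns at target 29. Hydrogenolysis (H2, Pd/C, THF/MeOH) removes only the benzyl ether and should give 5-ethoxy-7-hydroxy-8-[2-(4-hydroxyphenyl)-5,7-dimethoxy-4-oxo-4H-chromen-6-yl]-2-(4-methoxyphenyl)-4H-chromen-4-one F9. Anhydrous AlCl3 in MeCN at reflux, which dealkylates only ethers held in a six-membered chelate with a peri carbonyl, then frees the C5 and C5'' hydroxyls to give 29.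

**Further compounds**

F1 | step 5 | 4-(benzyloxy)-2,6-dimethoxybenzoic acid | COc1cc(OCc2ccccc2)cc(OC)c1C(=O)O
F2 | step 5 | 5-(benzyloxy)-2-bromo-1,3-dimethoxybenzene | COc1cc(OCc2ccccc2)cc(OC)c1Br
F3 | step 5 | 1-ethoxy-3,5-bis(methoxymethoxy)benzene | CCOc1cc(OCOC)cc(OCOC)c1
F4 | step 5 | [4-ethoxy-2,6-bis(methoxymethoxy)phenyl]boronic acid | CCOc1cc(OCOC)c(B(O)O)c(OCOC)c1
F5 | step 5 | 4'-(benzyloxy)-4-ethoxy-2',6'-dimethoxy-2,6-bis(methoxymethoxy)biphenyl | CCOc1cc(OCOC)c(-c2c(OC)cc(OCc3ccccc3)cc2OC)c(OCOC)c1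
F6 | step 5 | 4'-(benzyloxy)-4-ethoxy-2',6'-dimethoxybiphenyl-2,6-diol | CCOc1cc(O)c(-c2c(OC)cc(OCc3ccccc3)cc2OC)c(O)c1
F7 | step 11 | 3-[5-ethoxy-2-(4-methoxyphenyl)-4-oxo-7-[(triisopropylsilyl)oxy]-4H-chromen-8-yl]-6-hydroxy-2,4-dimethoxybenzaldehyde | CCOc1cc(O[Si](C(C)C)(C(C)C)C(C)C)c(-c2c(OC)c(C=O)c(O)cc2OC)c2oc(-c3ccc(OC)cc3)cc(=O)c12
F8 | step 11 | 5-ethoxy-8-[4-hydroxy-3-(1-hydroxyethyl)-2,6-dimethoxyphenyl]-2-(4-methoxyphenyl)-7-[(triisopropylsilyl)oxy]-4H-chromen-4-one (mixture of diastereomers) | CCOc1cc(O[Si](C(C)C)(C(C)C)C(C)C)c(-c2c(OC)c(C(C)O)c(O)cc2OC)c2oc(-c3ccc(OC)cc3)cc(=O)c12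
F9 | step 15 | 5-ethoxy-7-hydroxy-8-[2-(4-hydroxyphenyl)-5,7-dimethoxy-4-oxo-4H-chromen-6-yl]-2-(4-methoxyphenyl)-4H-chromen-4-one | CCOc1cc(O)c(-c2c(OC)cc3oc(-c4ccc(O)cc4)cc(=O)c3c2OC)c2oc(-c3ccc(OC)cc3)cc(=O)c12
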